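**Retrosynthetic overview**

1. The strategy rests on ring B: oxygen at C3' and C5', a carboxyl-level carbon on C2', the aroyl group on C1' and prenyl on C6' make it a disguised 2,4-dioxocyclohexane-1-carboxylate. Pestalone H therefore goes back (MOM removal, ester to CHO by reduction and reoxidation, dehydrogenation) to dione ester 17.
2. Key disconnection of 17 at C1'–C2' and C3'–C4': dimethyl malonate plus ene-dione 14, which already carries the complete ring A (C1 OMe, C2 Br, C3 Me, C4 Cl, C5 O-protected, C6 acyl).
3. Ene-dione 14 comes from arylglyoxal 10 and the C-prenylated ketophosphonate 13 by Horner–Wadsworth–Emmons olefination; 10 comes from ring A aldehyde 5 by alkenyl Grignard addition, oxidation and ozonolysis.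
4. Aldehyde 5 comes from symmetrical 2,6-dimethoxy-4-methylbenzaldehyde by chlorination, chelation-directed mono-demethylation, bromination of the last free position and MOM protection.
5. Ring order: ring A is bought and decorated; ring B is the only ring made, closed saturated in step 10 and aromatised in step 11.

Key step: step 10

Shorthand: Ar = 3-bromo-5-chloro-2-methoxy-6-(methoxymethoxy)-4-methylphenyl; prenyl = 3-methylbut-2-en-1-yl; MOM = methoxymethyl. Primed locants refer to ring B of the target.

Assumption: in step 2 the ether flanked by chlorine and the formyl group is taken to be the one cleaved, as expected for the more crowded ortho ether in a chelation-directed dealkylation; the constitution of 3 would be confirmed by NOE before step 3.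

Remark: compounds 7, 9, 13, 16, 17 and 20 are racemates or diastereomer mixtures; none of their stereocentres survives into the achiral target.

**Route**

Step 1
Reactants: 1 2,6-dimethoxy-4-methylbenzaldehyde
Product: 2 3-chloro-2,6-dimethoxy-4-methylbenzaldehyde
Conditions: NCS (1.0 equiv), DMF, 0 °C to rt
Reagents that add atoms: N-chlorosuccinimide, O=C1CCC(=O)N1Cl
Why: Electrophilic aromatic chlorination; C3 and C5 are equivalent, each ortho/para to both methoxy groups and meta to the formyl group, so monochlorination of the symmetrical arene has a single outcome and the first chlorine slows a second one.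

Step 2
Reactants: 2 3-chloro-2,6-dimethoxy-4-methylbenzaldehyde
Product: 3 3-chloro-2-hydroxy-6-methoxy-4-methylbenzaldehyde
Conditions: BCl3 (1.1 equiv), CH2Cl2, −78 to 0 °C; then H2O
Reagents that add atoms: none
Why: Chelation-directed ether cleavage ortho to a carbonyl group by a boron Lewis acid; the methoxy group wedged between chlorine and the formyl group is twisted out of the ring plane, is the more basic oxygen and should lose its methyl group with relief of strain, while the other ether stays.

Step 3
Reactants: 3 3-chloro-2-hydroxy-6-methoxy-4-methylbenzaldehyde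
Product: 4 3-bromo-5-chloro-6-hydroxy-2-methoxy-4-methylbenzaldehyde
Conditions: NBS (1.05 equiv), MeCN, 0 °C, dark
Reagents that add atoms: N-bromosuccinimide, O=C1CCC(=O)N1Br
Why: Electrophilic aromatic bromination at the only ring position left, which is para to the free phenol and ortho to the methoxy group, so no regiochemical question arises and polar, dark conditions keep the benzylic methyl group untouched.

Step 4
Reactants: 4 3-bromo-5-chloro-6-hydroxy-2-methoxy-4-methylbenzaldehyde
Product: 5 3-bromo-5-chloro-2-methoxy-6-(methoxymethoxy)-4-methylbenzaldehyde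
Conditions: NaH, MOMCl, DMF, 0 °C
Reagents that add atoms: chloromethyl methyl ether, COCCl
Why: O-Alkylation of the sodium phenoxide (Williamson type) gives the MOM acetal, which keeps the ortho phenoxide from adding to the later ene-dione and falls off with acid at the end.

Step 5
Reactants: 5 3-bromo-5-chloro-2-methoxy-6-(methoxymethoxy)-4-methylbenzaldehyde; 6 2-methylprop-1-enylmagnesium bromide
Product: 7 (±)-1-Ar-3-methylbut-2-en-1-ol
Conditions: THF, −40 to 0 °C; then sat. aq. NH4Cl
Reagents that add atoms: none
Why: Grignard 1,2-addition to the aldehyde; the aryl bromide does not exchange with an alkenylmagnesium halide at this temperature, and the new carbinol centre is racemic and removed in step 6.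

Step 6
Reactants: 7 (±)-1-Ar-3-methylbut-2-en-1-ol
Product: 8 1-Ar-3-methylbut-2-en-1-one
Conditions: DMP, CH2Cl2, 0 °C to rt
Reagents that add atoms: none
Why: Dess–Martin oxidation of a secondary allylic benzylic alcohol under nearly neutral conditions that spare the MOM acetal and the trisubstituted alkene.

Step 7
Reactants: 8 1-Ar-3-methylbut-2-en-1-one
Product: 10 2-Ar-2-oxoacetaldehyde, via trioxolane ozonide 9 (not isolated)
Conditions: O3, CH2Cl2, −78 °C; then Me2S, −78 °C to rt; used at once without chromatography
Reagents that add atoms: ozone, [O-][O+]=O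
Why: Ozonolysis with reductive work-up; the trisubstituted alkene reacts far faster than the fully substituted, acceptor-bearing arene, and the neutral, anhydrous conditions deliver the α-keto aldehyde without the acidic medium of a selenium dioxide oxidation, which would endanger the MOM group.

Step 8
Reactants: 11 dimethyl (2-oxopropyl)phosphonate; 12 prenyl bromide
Product: 13 (±)-dimethyl (6-methyl-2-oxohept-5-en-3-yl)phosphonate
Conditions: NaH (1.0 equiv), THF, 0 °C; then 12 (0.9 equiv), 0 °C to rt
Reagents that add atoms: none
Why: C-Alkylation of the sodium salt of a β-ketophosphonate with a reactive allylic bromide, as with acetoacetate; a slight excess of 11 limits dialkylation and the stereocentre is lost in step 9.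

Step 9
Reactants: 13 (±)-dimethyl (6-methyl-2-oxohept-5-en-3-yl)phosphonate; 10 2-Ar-2-oxoacetaldehyde
Product: 14 (E)-1-Ar-3-prenylpent-2-ene-1,4-dione
Conditions: 13 (1.2 equiv), NaH (1.1 equiv), THF, 0 °C; then 10, −78 to 0 °C
Reagents that add atoms: none
Why: Horner–Wadsworth–Emmons olefination of an α-substituted β-ketophosphonate with a very electrophilic α-keto aldehyde; only the formyl carbon reacts because the aryl ketone is shielded by two ortho substituents, the aroyl group is expected trans to acetyl, and either alkene isomer would serve step 10.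

Step 10
Reactants: 14 (E)-1-Ar-3-prenylpent-2-ene-1,4-dione; 15 dimethyl malonate
Product: 17 methyl 6-(Ar-carbonyl)-2,4-dioxo-5-prenylcyclohexane-1-carboxylate (racemic all-trans), via open-chain malonate adduct 16 (not isolated)
Conditions: 15 (1.5 equiv), NaOMe (0.2 equiv), MeOH, 0 °C to rt; then NaOMe (1.5 equiv), reflux; cold 1 M HCl to pH 3–4
Reagents that add atoms: none
Why: Catalytic methoxide generates the malonate anion, which adds to C1', the unsubstituted β-carbon of the acetyl enone (bond C1'–C2'), to give 16; with a full equivalent of methoxide at reflux the methyl ketone enolate C4' of 16 attacks one malonate ester carbonyl (bond C3'–C4') and expels methoxide, and deprotonation of the resulting 1,3-dione makes the sequence irreversible. The closest known reaction type is the malonate Michael–Claisen (Dieckmann-type) route from α,β-unsaturated methyl ketones to dihydroresorcylates. Ring B closes in a 6-(enolendo)-exo-trig acylation. The three new stereocentres (C1', C2', C6') all lie α to carbonyl groups, should equilibrate under the basic conditions to the all-equatorial, all-trans racemate, and disappear on aromatisation. The step needs site selectivity in the addition (C1', not C6') and in the closure (six-ring acylation, not five-ring aldol onto the aryl ketone): prenyl makes C6' a fully substituted, slow acceptor carbon whose adduct can revert, the aryl ketone is shielded by its two ortho substituents, and only the Claisen product is drained off as a stable enolate.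

Step 11
Reactants: 17 methyl 6-(Ar-carbonyl)-2,4-dioxo-5-prenylcyclohexane-1-carboxylate
Product: 18 methyl 2-(Ar-carbonyl)-4,6-dihydroxy-3-prenylbenzoate
Conditions: DDQ (1.05 equiv), 1,4-dioxane, rt to 60 °C
Reagents that add atoms: none
Why: Quinone dehydrogenation of a dihydroresorcylate, in which removal of two hydrogens from the enolised dione gives a dienone that tautomerises to the resorcinol; one equivalent of oxidant and the acceptor-substituted product ring should hold back attack at the prenyl group.

Step 12
Reactants: 18 methyl 2-(Ar-carbonyl)-4,6-dihydroxy-3-prenylbenzoate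
Product: 19 methyl 2-(Ar-carbonyl)-4,6-bis(methoxymethoxy)-3-prenylbenzoate
Conditions: NaH (2.5 equiv), MOMCl (2.5 equiv), DMF, 0 °C to rt
Reagents that add atoms: chloromethyl methyl ether, COCCl
Why: O-Alkylation of both phenoxides, the chelated one included, so that hydride reduction and Swern oxidation meet no free phenol and all three acetals can leave together at the end.

Step 13
Reactants: 19 methyl 2-(Ar-carbonyl)-4,6-bis(methoxymethoxy)-3-prenylbenzoate
Product: 20 (±)-Ar[2-(hydroxymethyl)-3,5-bis(methoxymethoxy)-6-prenylphenyl]methanol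
Conditions: LiAlH4 (excess), THF, 0 °C to rt; then H2O, 15% aq. NaOH, H2O
Reagents that add atoms: none
Why: Exhaustive hydride reduction takes the ester and the unprotectable diaryl ketone (and any phthalide formed on the way) to the diol, sparing the aryl halides, acetals and alkene at this temperature; the carbinol centre is racemic and removed in step 14.

Step 14
Reactants: 20 (±)-Ar[2-(hydroxymethyl)-3,5-bis(methoxymethoxy)-6-prenylphenyl]methanol
Product: 21 2-(Ar-carbonyl)-4,6-bis(methoxymethoxy)-3-prenylbenzaldehyde
Conditions: (COCl)2 (5 equiv), DMSO (10 equiv), CH2Cl2, −78 °C; then Et3N (15 equiv), −78 to 0 °C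
Reagents that add atoms: none
Why: Twofold Swern oxidation, in which both hydroxyl groups are converted to alkoxysulfonium ions at −78 °C before base is added, so that no hydroxy aldehyde is present to close to a lactol and be oxidised on to a phthalide.

Step 15
Reactants: 21 2-(Ar-carbonyl)-4,6-bis(methoxymethoxy)-3-prenylbenzaldehyde
Product: 22 pestalone H
Conditions: 3 M aq. HCl, MeOH–THF, rt to 40 °C
Reagents that add atoms: none
Why: Acid-catalysed hydrolysis of the three aryl MOM acetals, two of them activated by ortho carbonyl groups, under conditions mild enough for ortho-prenylphenols and free of the base that would trigger hydride shift between the formyl and keto groups.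

**Compound list**

1 | 2,6-dimethoxy-4-methylbenzaldehyde | COc1cc(C)cc(OC)c1C=O | starting material
2 | 3-chloro-2,6-dimethoxy-4-methylbenzaldehyde | COc1cc(C)c(Cl)c(OC)c1C=O | intermediate
3 | 3-chloro-2-hydroxy-6-methoxy-4-methylbenzaldehyde | COc1cc(C)c(Cl)c(O)c1C=O | intermediate
4 | 3-bromo-5-chloro-6-hydroxy-2-methoxy-4-methylbenzaldehyde | COc1c(Br)c(C)c(Cl)c(O)c1C=O | intermediate
5 | 3-bromo-5-chloro-2-methoxy-6-(methoxymethoxy)-4-methylbenzaldehyde | COCOc1c(Cl)c(C)c(Br)c(OC)c1C=O | intermediate
6 | 2-methylprop-1-enylmagnesium bromide | CC(C)=C[Mg]Br | starting material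
7 | (±)-1-[3-bromo-5-chloro-2-methoxy-6-(methoxymethoxy)-4-methylphenyl]-3-methylbut-2-en-1-ol | CC(C)=CC(O)c1c(OC)c(Br)c(C)c(Cl)c1OCOC | intermediate
8 | 1-[3-bromo-5-chloro-2-methoxy-6-(methoxymethoxy)-4-methylphenyl]-3-methylbut-2-en-1-one | CC(C)=CC(=O)c1c(OC)c(Br)c(C)c(Cl)c1OCOC | intermediate
9 | (±)-[3-bromo-5-chloro-2-methoxy-6-(methoxymethoxy)-4-methylphenyl](5,5-dimethyl-1,2,4-trioxolan-3-yl)methanone | CC1(C)OOC(O1)C(=O)c1c(OC)c(Br)c(C)c(Cl)c1OCOC | intermediate
10 | 2-[3-bromo-5-chloro-2-methoxy-6-(methoxymethoxy)-4-methylphenyl]-2-oxoacetaldehyde | O=CC(=O)c1c(OC)c(Br)c(C)c(Cl)c1OCOC | intermediate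
11 | dimethyl (2-oxopropyl)phosphonate | COP(=O)(CC(C)=O)OC | starting material
12 | 1-bromo-3-methylbut-2-ene (prenyl bromide) | CC(C)=CCBr | starting material
13 | (±)-dimethyl (6-methyl-2-oxohept-5-en-3-yl)phosphonate | COP(=O)(OC)C(CC=C(C)C)C(C)=O | intermediate
14 | (E)-1-[3-bromo-5-chloro-2-methoxy-6-(methoxymethoxy)-4-methylphenyl]-3-(3-methylbut-2-en-1-yl)pent-2-ene-1,4-dione | CC(=O)/C(CC=C(C)C)=C/C(=O)c1c(OC)c(Br)c(C)c(Cl)c1OCOC | intermediate
15 | dimethyl malonate | COC(=O)CC(=O)OC | starting material
16 | dimethyl 2-{3-acetyl-1-[3-bromo-5-chloro-2-methoxy-6-(methoxymethoxy)-4-methylphenyl]-6-methyl-1-oxohept-5-en-2-yl}propanedioate (diastereomer mixture) | COC(=O)C(C(=O)OC)C(C(=O)c1c(OC)c(Br)c(C)c(Cl)c1OCOC)C(CC=C(C)C)C(C)=O | intermediate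
17 | methyl 6-[3-bromo-5-chloro-2-methoxy-6-(methoxymethoxy)-4-methylbenzoyl]-5-(3-methylbut-2-en-1-yl)-2,4-dioxocyclohexane-1-carboxylate, racemic, all-trans, drawn as the diketo tautomer | COC(=O)[C@H]1C(=O)CC(=O)[C@@H](CC=C(C)C)[C@@H]1C(=O)c1c(OC)c(Br)c(C)c(Cl)c1OCOC | intermediate
18 | methyl 2-[3-bromo-5-chloro-2-methoxy-6-(methoxymethoxy)-4-methylbenzoyl]-4,6-dihydroxy-3-(3-methylbut-2-en-1-yl)benzoate | COC(=O)c1c(O)cc(O)c(CC=C(C)C)c1C(=O)c1c(OC)c(Br)c(C)c(Cl)c1OCOC | intermediate
19 | methyl 2-[3-bromo-5-chloro-2-methoxy-6-(methoxymethoxy)-4-methylbenzoyl]-4,6-bis(methoxymethoxy)-3-(3-methylbut-2-en-1-yl)benzoate | COC(=O)c1c(OCOC)cc(OCOC)c(CC=C(C)C)c1C(=O)c1c(OC)c(Br)c(C)c(Cl)c1OCOC | intermediate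
20 | (±)-[3-bromo-5-chloro-2-methoxy-6-(methoxymethoxy)-4-methylphenyl][2-(hydroxymethyl)-3,5-bis(methoxymethoxy)-6-(3-methylbut-2-en-1-yl)phenyl]methanol | OCc1c(OCOC)cc(OCOC)c(CC=C(C)C)c1C(O)c1c(OC)c(Br)c(C)c(Cl)c1OCOC | intermediate
21 | 2-[3-bromo-5-chloro-2-methoxy-6-(methoxymethoxy)-4-methylbenzoyl]-4,6-bis(methoxymethoxy)-3-(3-methylbut-2-en-1-yl)benzaldehyde | O=Cc1c(OCOC)cc(OCOC)c(CC=C(C)C)c1C(=O)c1c(OC)c(Br)c(C)c(Cl)c1OCOC | intermediate
22 | pestalone H, 2-(3-bromo-5-chloro-6-hydroxy-2-methoxy-4-methylbenzoyl)-4,6-dihydroxy-3-(3-methylbut-2-en-1-yl)benzaldehyde | COc1c(Br)c(C)c(Cl)c(O)c1C(=O)c1c(C=O)c(O)cc(O)c1CC=C(C)C | target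

**Step count**

Total: 15 steps. Longest linear sequence: 14 steps (steps 1–7 and 9–15 from compound 1); step 8 is a one-step branch.

**Steps most likely to fail**

Step 10. Under alkoxide the ene-dione may lose a proton from the prenyl methylene and drift into a deconjugated dienone, or malonate and methoxide may add and leave again without the adduct ever closing, so that material is consumed before ring B forms. The fallback sets out from 10 and 15 and comes back at 17; it builds the same open-chain adduct by making the C1'–C6' bond, so that no ene-dione meets alkoxide. Glyoxal 10 is condensed with dimethyl malonate 15 (piperidinium acetate, toluene, 4 Å sieves, rt to 50 °C; Knoevenagel condensation) to dimethyl 2-[2-Ar-2-oxoethylidene]propanedioate F1. Commercial 6-methylhept-5-en-2-one is converted with Me3SiCl, NaI and Et3N in MeCN into its more substituted silyl enol ether, (Z)-trimethyl[(6-methylhepta-2,5-dien-2-yl)oxy]silane F2. Mukaiyama–Michael addition of F2 to F1 (Cu(OTf)2 10 mol %, CH2Cl2, −78 °C, then dilute acid) should give 16, now isolated; the alkylidene malonate can only accept at C1'. Adduct 16 is then cyclised with NaOMe in MeOH at reflux to 17.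

Step 11. The quinone may abstract hydride from the benzylic, allylic methylene of the newly formed ortho-prenylphenol and close a 2,2-dimethylchromene, or it may fail to engage the acceptor-substituted enol at a useful rate. The fallback sets out from 17 and comes back at 18; it replaces hydride abstraction by a palladium-mediated dehydrosilylation in which the phenol next to prenyl stays silylated until work-up. Dione ester 17 is silylated (Me3SiOTf, Et3N, CH2Cl2, 0 °C) to methyl 6-(Ar-carbonyl)-5-prenyl-2,4-bis(trimethylsilyloxy)cyclohexa-1,3-diene-1-carboxylate F3. Treatment with Pd(OAc)2 (1.1 equiv, MeCN, rt; Saegusa–Ito oxidation) should give, after tautomerisation, methyl 2-(Ar-carbonyl)-6-hydroxy-3-prenyl-4-(trimethylsilyloxy)benzoate F4. Its silyl ether is cleaved on work-up with dilute citric acid in aqueous MeOH to give 18.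

Step 14. After the first of the two oxidations the remaining hydroxyl may add to the new carbonyl group and the lactol may be oxidised on to a 3-arylphthalide, or the crowded benzhydrol may be activated too slowly and stay behind. The fallback sets out from 20 and comes back at 21; it separates the two oxidations in time with a protecting group. The primary alcohol of 20 is silylated selectively (t-BuMe2SiCl, imidazole, DMF, 0 °C) to Ar[2-(tert-butyldimethylsilyloxymethyl)-3,5-bis(methoxymethoxy)-6-prenylphenyl]methanol F5. The benzhydrol is oxidised (DMP, CH2Cl2, rt) to Ar[2-(tert-butyldimethylsilyloxymethyl)-3,5-bis(methoxymethoxy)-6-prenylphenyl]methanone F6. The silyl ether is removed (HF·pyridine, THF–pyridine, 0 °C) to give Ar[2-(hydroxymethyl)-3,5-bis(methoxymethoxy)-6-prenylphenyl]methanone F7. Its primary alcohol is oxidised (DMP, CH2Cl2, rt) to 21; a keto alcohol has no path to a lactone.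

**Further compounds**

F1 | step 10 | dimethyl 2-{2-[3-bromo-5-chloro-2-methoxy-6-(methoxymethoxy)-4-methylphenyl]-2-oxoethylidene}propanedioate | COC(=O)C(=CC(=O)c1c(OC)c(Br)c(C)c(Cl)c1OCOC)C(=O)OC
F2 | step 10 | (Z)-trimethyl[(6-methylhepta-2,5-dien-2-yl)oxy]silane | C/C(O[Si](C)(C)C)=C/CC=C(C)C
F3 | step 11 | methyl 6-[3-bromo-5-chloro-2-methoxy-6-(methoxymethoxy)-4-methylbenzoyl]-5-(3-methylbut-2-en-1-yl)-2,4-bis(trimethylsilyloxy)cyclohexa-1,3-diene-1-carboxylate, racemic, trans | COC(=O)C1=C(O[Si](C)(C)C)C=C(O[Si](C)(C)C)[C@@H](CC=C(C)C)[C@@H]1C(=O)c1c(OC)c(Br)c(C)c(Cl)c1OCOC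
F4 | step 11 | methyl 2-[3-bromo-5-chloro-2-methoxy-6-(methoxymethoxy)-4-methylbenzoyl]-6-hydroxy-3-(3-methylbut-2-en-1-yl)-4-(trimethylsilyloxy)benzoate | COC(=O)c1c(O)cc(O[Si](C)(C)C)c(CC=C(C)C)c1C(=O)c1c(OC)c(Br)c(C)c(Cl)c1OCOC
F5 | step 14 | (±)-[3-bromo-5-chloro-2-methoxy-6-(methoxymethoxy)-4-methylphenyl][2-(tert-butyldimethylsilyloxymethyl)-3,5-bis(methoxymethoxy)-6-(3-methylbut-2-en-1-yl)phenyl]methanol | CC(C)(C)[Si](C)(C)OCc1c(OCOC)cc(OCOC)c(CC=C(C)C)c1C(O)c1c(OC)c(Br)c(C)c(Cl)c1OCOC
F6 | step 14 | [3-bromo-5-chloro-2-methoxy-6-(methoxymethoxy)-4-methylphenyl][2-(tert-butyldimethylsilyloxymethyl)-3,5-bis(methoxymethoxy)-6-(3-methylbut-2-en-1-yl)phenyl]methanone | CC(C)(C)[Si](C)(C)OCc1c(OCOC)cc(OCOC)c(CC=C(C)C)c1C(=O)c1c(OC)c(Br)c(C)c(Cl)c1OCOC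
F7 | step 14 | [3-bromo-5-chloro-2-methoxy-6-(methoxymethoxy)-4-methylphenyl][2-(hydroxymethyl)-3,5-bis(methoxymethoxy)-6-(3-methylbut-2-en-1-yl)phenyl]methanone | OCc1c(OCOC)cc(OCOC)c(CC=C(C)C)c1C(=O)c1c(OC)c(Br)c(C)c(Cl)c1OCOC
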